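## Retrosynthetic overview

- Feature: in ring A the lactone oxygen O1 (on C8a) and the methine C4 (on C4a) sit on adjacent carbons, and C5, the other neighbour of C4a, carries oxygen. Ring A can therefore enter as the aryne C4a≡C8a, polarised by the C5 oxygen.
- Key disconnection (ring B, the only ring formed): C8a–O1, C4a–C4, C3–C4 and O1–C2 in one operation from an ortho-silylaryl triflate (ring A), DMF (O1 and C4) and the silyl ketene acetal of a ring-C arylacetate (C2 and C3).
- Aryne precursor: 5-methoxyresorcinol → mono-MOM ether → O-carbamate → ortho-silylation between the two oxygens → phenol → triflate. Ring-C piece: 2,4-dihydroxyphenylacetic acid → methyl ester → bis-allyl ether.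
- Endgame: free O5, form its 1,1-dimethylallyl ether, aromatic Claisen rearrangement to C6 (C4a is blocked), then remove the ring-C allyl groups with zerovalent palladium.
- Ring order: rings A and C are bought, ring B is closed in step 9.

Key step: step 9

Remark on the chemistry: coumarin numbering is used throughout (ring A = benzo ring, ring B = lactone ring, ring C = the 2,4-dioxygenated phenyl ring on C3). The target has no stereocentre. The double-bond geometry of 12 and the transient sp3 centres of 15, 17 and 23 are lost in the products and are therefore drawn without configuration.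

## Route

Step 1
Reactants: 1 5-methoxyresorcinol
Product: 2 3-methoxy-5-(methoxymethoxy)phenol
Conditions: MOMCl (1 equiv), K2CO3, acetone, 0 °C to rt
Reagents that add atoms: chloromethyl methyl ether (MOMCl), COCCl
Why: Williamson-type O-alkylation of the phenoxide; 1 is symmetrical, so limiting the chloride should give the mono-ether, separable from diol and bis-ether, which can both be recycled.

Step 2
Reactants: 2 3-methoxy-5-(methoxymethoxy)phenol
Product: 3 3-methoxy-5-(methoxymethoxy)phenyl N,N-diethylcarbamate
Conditions: Et2NCOCl, K2CO3, MeCN, reflux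
Reagents that add atoms: diethylcarbamoyl chloride, CCN(CC)C(Cl)=O
Why: O-carbamoylation (acyl substitution) places the strongest ortho-directing group on the oxygen that will be replaced by O1.

Step 3
Reactants: 3 3-methoxy-5-(methoxymethoxy)phenyl N,N-diethylcarbamate
Product: 5 5-methoxy-3-(methoxymethoxy)-2-(trimethylsilyl)phenyl N,N-diethylcarbamate, via aryllithium 4 (not isolated)
Conditions: s-BuLi, TMEDA, THF, −78 °C; then TMSCl, −78 °C to rt
Reagents that add atoms: chlorotrimethylsilane (TMSCl), C[Si](C)(C)Cl
Why: Directed ortho-metalation: the carbamate and the chelating MOM ether cooperate, so lithiation should occur at the one carbon lying between them and not beside the weaker methoxy director, and the low temperature holds back the anionic ortho-Fries shift before the silyl quench.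

Step 4
Reactants: 5 5-methoxy-3-(methoxymethoxy)-2-(trimethylsilyl)phenyl N,N-diethylcarbamate
Product: 6 5-methoxy-3-(methoxymethoxy)-2-(trimethylsilyl)phenol
Conditions: LiAlH4, THF, 0 °C to reflux; aq. potassium sodium tartrate (KNaC4H4O6)
Reagents that add atoms: none
Why: Reductive carbamate cleavage (hydride attack at the carbonyl expels the phenoxide) is a non-acidic method that leaves the MOM acetal and the protodesilylation-prone electron-rich aryl–silicon bond alone.

Step 5
Reactants: 6 5-methoxy-3-(methoxymethoxy)-2-(trimethylsilyl)phenol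
Product: 7 5-methoxy-3-(methoxymethoxy)-2-(trimethylsilyl)phenyl trifluoromethanesulfonate
Conditions: PhNTf2, DBU, MeCN, rt
Reagents that add atoms: N-phenylbis(trifluoromethanesulfonimide) (PhNTf2), O=S(=O)(N(c1ccccc1)S(=O)(=O)C(F)(F)F)C(F)(F)F
Why: O-triflation of the hindered phenoxide with a mild triflyl donor generates no acid, so the ortho-silyl and MOM groups should persist.

Step 6
Reactants: 8 2,4-dihydroxyphenylacetic acid
Product: 9 methyl 2-(2,4-dihydroxyphenyl)acetate
Conditions: MeOH, H2SO4 (cat.), reflux
Reagents that add atoms: methanol, CO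
Why: Fischer esterification; in methanol the open methyl ester is favoured over the benzofuranone lactone.

Step 7
Reactants: 9 methyl 2-(2,4-dihydroxyphenyl)acetate
Product: 10 methyl 2-[2,4-bis(allyloxy)phenyl]acetate
Conditions: allyl bromide, K2CO3, acetone, reflux
Reagents that add atoms: allyl bromide, C=CCBr
Why: Williamson etherification of both phenols; allyl ethers tolerate fluoride, enolate and acid and come off at the end under neutral conditions that spare a prenyl group.

Step 8
Reactants: 10 methyl 2-[2,4-bis(allyloxy)phenyl]acetate
Product: 12 methyl trimethylsilyl ketene acetal of 10 {[2-(2,4-bis(allyloxy)phenyl)-1-methoxyethenyl]oxy}trimethylsilane (E/Z mixture), via lithium enolate 11 (not isolated)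
Conditions: LiN(iPr)2, THF, −78 °C; then TMSCl, −78 °C to rt; non-aqueous work-up, used crude
Reagents that add atoms: chlorotrimethylsilane (TMSCl), C[Si](C)(C)Cl
Why: Kinetic ester enolisation and O-silylation of the lithium enolate give the ketene silyl acetal; a methyl ester is used so that no Ireland–Claisen pathway exists, and the aryl allyl ethers are inert to the amide base at −78 °C.

Step 9
Reactants: 7 5-methoxy-3-(methoxymethoxy)-2-(trimethylsilyl)phenyl trifluoromethanesulfonate; 12 silyl ketene acetal; 13 N,N-dimethylformamide (also the solvent)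
Product: 18 7-methoxy-5-(methoxymethoxy)-3-[2,4-bis(allyloxy)phenyl]coumarin, via aryne 14 (not isolated), via benzoxetene 15 (not isolated), via ortho-quinone methide 16 (not isolated), via aminodihydrocoumarin 17 (not isolated)
Conditions: CsF, DMF, 0 °C to rt
Reagents that add atoms: none
Why: Fluoride removes the silyl group of 7 and triflate departs to give aryne 14 (C4a≡C8a); the carbonyl oxygen of DMF adds to C8a, the aryne carbon remote from the C5 oxygen, the aryl anion that develops at C4a closes on the iminium carbon (4-exo-trig) to benzoxetene 15, and 4π electrocyclic opening gives ortho-quinone methide 16 with NMe2 on C4. Fluoride also unmasks the ester enolate from 12 in low stationary concentration, and this adds to C4 of 16 (conjugate addition that rearomatises ring A) to make C3–C4. The C8a phenoxide so formed attacks the methyl ester in a 6-exo-trig acyl substitution that closes lactone ring B (O1–C2) and gives 17, and base-mediated E1cB loss of dimethylamine across C3–C4 delivers the coumarin. The closest known reaction type is the three-component coupling of arynes, formamides and carbon acids or ketene silyl acetals to coumarins by way of ortho-quinone methides. No stereocentre remains in 18, the centres of 15 and 17 being transient. The step needs regioselective addition to the unsymmetrical aryne, secured by the C5 alkoxy group beside the triple bond (aryne distortion and inductive stabilisation of the C4a anion; the C7 methoxy group is too far away to matter), and it needs DMF to reach the aryne before the carbon nucleophile, secured by using DMF as solvent and keeping the enolate masked as its silyl ether.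

Step 10
Reactants: 18 7-methoxy-5-(methoxymethoxy)-3-[2,4-bis(allyloxy)phenyl]coumarin
Product: 19 5-hydroxy-7-methoxy-3-[2,4-bis(allyloxy)phenyl]coumarin
Conditions: HCl (cat.), MeOH/THF, 50 °C
Reagents that add atoms: none
Why: Acid-catalysed acetal exchange with methanol removes the MOM group alone; aryl allyl ethers, the aryl methyl ether and the coumarin lactone are stable to it.

Step 11
Reactants: 19 5-hydroxy-7-methoxy-3-[2,4-bis(allyloxy)phenyl]coumarin; 20 3-chloro-3-methylbut-1-yne
Product: 21 7-methoxy-5-[(2-methylbut-3-yn-2-yl)oxy]-3-[2,4-bis(allyloxy)phenyl]coumarin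
Conditions: DBU, CuCl2 (cat.), MeCN, 0 °C to rt
Reagents that add atoms: none
Why: Copper-catalysed propargylic etherification of the only free phenol (through a copper acetylide/allenylidene ion pair) forms the tertiary ether that direct SN2 cannot give.

Step 12
Reactants: 21 7-methoxy-5-[(2-methylbut-3-yn-2-yl)oxy]-3-[2,4-bis(allyloxy)phenyl]coumarin
Product: 22 7-methoxy-5-[(2-methylbut-3-en-2-yl)oxy]-3-[2,4-bis(allyloxy)phenyl]coumarin
Conditions: H2 (1 atm), Pd/CaCO3 poisoned with Pb(OAc)2, quinoline, EtOAc, rt, stopped after one equivalent
Reagents that add atoms: none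
Why: Lindlar-type semihydrogenation: the terminal alkyne binds the poisoned palladium far more strongly than the monosubstituted alkenes (new vinyl group and ring-C allyl ethers) or the hindered C3=C4 bond, so reduction should stop at the alkene.

Step 13
Reactants: 22 7-methoxy-5-[(2-methylbut-3-en-2-yl)oxy]-3-[2,4-bis(allyloxy)phenyl]coumarin
Product: 24 5-hydroxy-7-methoxy-6-(3-methylbut-2-enyl)-3-[2,4-bis(allyloxy)phenyl]coumarin, via dienone 23 (not isolated)
Conditions: PhNEt2, 130 °C
Reagents that add atoms: none
Why: Aromatic Claisen ([3,3]-sigmatropic) rearrangement: C4a carries no hydrogen, so the allyl unit is delivered with inversion to C6 as a prenyl group and dienone 23 tautomerises to the phenol; the tertiary ether should rearrange well below the temperature at which the primary allyl ethers of ring C react.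

Step 14
Reactants: 24 5-hydroxy-7-methoxy-6-(3-methylbut-2-enyl)-3-[2,4-bis(allyloxy)phenyl]coumarin
Product: 25 3-(2,4-dihydroxyphenyl)-5-hydroxy-7-methoxy-6-(3-methylbut-2-enyl)coumarin (CNP0305155.0)
Conditions: Pd(PPh3)4 (cat.), morpholine, THF, rt
Reagents that add atoms: none
Why: Tsuji–Trost deallylation: zerovalent palladium ionises the two aryl allyl ethers and morpholine captures the π-allyl units, under neutral conditions that avoid acid-induced chroman formation from the ortho-prenylphenol.

## Compound list

1 | 5-methoxyresorcinol | COc1cc(O)cc(O)c1 | starting material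
2 | 3-methoxy-5-(methoxymethoxy)phenol | COCOc1cc(O)cc(OC)c1 | intermediate
3 | 3-methoxy-5-(methoxymethoxy)phenyl N,N-diethylcarbamate | CCN(CC)C(=O)Oc1cc(OC)cc(OCOC)c1 | intermediate
4 | aryllithium of 3, lithium on the carbon between the carbamate and MOM oxygens (transient) | CCN(CC)C(=O)Oc1cc(OC)cc(OCOC)c1[Li] | intermediate
5 | 5-methoxy-3-(methoxymethoxy)-2-(trimethylsilyl)phenyl N,N-diethylcarbamate | CCN(CC)C(=O)Oc1cc(OC)cc(OCOC)c1[Si](C)(C)C | intermediate
6 | 5-methoxy-3-(methoxymethoxy)-2-(trimethylsilyl)phenol | COCOc1cc(OC)cc(O)c1[Si](C)(C)C | intermediate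
7 | 5-methoxy-3-(methoxymethoxy)-2-(trimethylsilyl)phenyl trifluoromethanesulfonate | COc1cc(OCOC)c([Si](C)(C)C)c(OS(=O)(=O)C(F)(F)F)c1 | intermediate
8 | 2,4-dihydroxyphenylacetic acid | OC(=O)Cc1ccc(O)cc1O | starting material
9 | methyl 2-(2,4-dihydroxyphenyl)acetate | COC(=O)Cc1ccc(O)cc1O | intermediate
10 | methyl 2-[2,4-bis(allyloxy)phenyl]acetate | COC(=O)Cc1ccc(OCC=C)cc1OCC=C | intermediate
11 | lithium enolate of 10 (transient) | COC(=Cc1ccc(OCC=C)cc1OCC=C)O[Li] | intermediate
12 | {[2-(2,4-bis(allyloxy)phenyl)-1-methoxyethenyl]oxy}trimethylsilane, E/Z mixture | COC(O[Si](C)(C)C)=Cc1ccc(OCC=C)cc1OCC=C | intermediate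
13 | N,N-dimethylformamide | CN(C)C=O | starting material
14 | 5-methoxy-3-(methoxymethoxy)benzyne, triple bond C4a≡C8a (transient) | COC1=CC#CC(OCOC)=C1 | intermediate
15 | 2-(dimethylamino)-5-methoxy-3-(methoxymethoxy)-2H-1-benzoxete, racemic (transient) | CN(C)C1Oc2cc(OC)cc(OCOC)c21 | intermediate
16 | 6-[(dimethylamino)methylidene]-3-methoxy-5-(methoxymethoxy)cyclohexa-2,4-dien-1-one (transient) | CN(C)C=C1C(OCOC)=CC(OC)=CC1=O | intermediate
17 | 4-(dimethylamino)-7-methoxy-5-(methoxymethoxy)-3-[2,4-bis(allyloxy)phenyl]-3,4-dihydrocoumarin, diastereomer mixture (transient) | COc1cc2OC(=O)C(c3ccc(OCC=C)cc3OCC=C)C(N(C)C)c2c(OCOC)c1 | intermediate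
18 | 7-methoxy-5-(methoxymethoxy)-3-[2,4-bis(allyloxy)phenyl]coumarin | COc1cc2oc(=O)c(-c3ccc(OCC=C)cc3OCC=C)cc2c(OCOC)c1 | intermediate
19 | 5-hydroxy-7-methoxy-3-[2,4-bis(allyloxy)phenyl]coumarin | COc1cc2oc(=O)c(-c3ccc(OCC=C)cc3OCC=C)cc2c(O)c1 | intermediate
20 | 3-chloro-3-methylbut-1-yne | CC(C)(Cl)C#C | starting material
21 | 7-methoxy-5-[(2-methylbut-3-yn-2-yl)oxy]-3-[2,4-bis(allyloxy)phenyl]coumarin | COc1cc2oc(=O)c(-c3ccc(OCC=C)cc3OCC=C)cc2c(OC(C)(C)C#C)c1 | intermediate
22 | 7-methoxy-5-[(2-methylbut-3-en-2-yl)oxy]-3-[2,4-bis(allyloxy)phenyl]coumarin | COc1cc2oc(=O)c(-c3ccc(OCC=C)cc3OCC=C)cc2c(OC(C)(C)C=C)c1 | intermediate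
23 | 6H-dienone tautomer of 24 (C5 ketone, prenyl and H on C6), racemic (transient) | COC1=CC2=C(C=C(c3ccc(OCC=C)cc3OCC=C)C(=O)O2)C(=O)C1CC=C(C)C | intermediate
24 | 5-hydroxy-7-methoxy-6-(3-methylbut-2-enyl)-3-[2,4-bis(allyloxy)phenyl]coumarin | COc1cc2oc(=O)c(-c3ccc(OCC=C)cc3OCC=C)cc2c(O)c1CC=C(C)C | intermediate
25 | 3-(2,4-dihydroxyphenyl)-5-hydroxy-7-methoxy-6-(3-methylbut-2-enyl)coumarin | COc1cc2oc(=O)c(-c3ccc(O)cc3O)cc2c(O)c1CC=C(C)C | target

## Step count and risks

Total steps: 14. Longest linear sequence: 11 (steps 1–5 and 9–14).

**Step 9 (key step).** The three components may fail to combine in the required order. The fluoride-released enolate may add directly to aryne 14 (α-arylation), the ketene acetal may be protodesilylated before 16 has formed, or phenoxide intermediates may be arylated by further aryne. The fallback sets out from 7 and 10 and returns at 18. The aryne insertion is run without a carbon nucleophile: 7 is treated with CsF in DMF and the resulting 16 is hydrolysed on aqueous work-up to 2-hydroxy-4-methoxy-6-(methoxymethoxy)benzaldehyde F1. Ester 10 is saponified (LiOH, THF/H2O) to 2-[2,4-bis(allyloxy)phenyl]acetic acid F2. F1 and F2 are then condensed under Perkin–Oglialoro conditions (Ac2O, Et3N, 110 °C), where O-acylation of the salicylaldehyde is followed by intramolecular aldol condensation and dehydration, to give 18.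

**Step 13 (Claisen rearrangement).** The tertiary allyl ether may ionise with loss of isoprene and return to 19 instead of rearranging. If the temperature has to be raised, the ring-C allyl ethers may begin their own Claisen rearrangement. The fallback sets out from 19, bypasses steps 11–13 and returns at 24. O-Prenylation of 19 (prenyl bromide, K2CO3, acetone) gives 7-methoxy-5-(3-methylbut-2-enyloxy)-3-[2,4-bis(allyloxy)phenyl]coumarin F3. A solid-acid-promoted [1,3] shift of the prenyl group (magnesium silicate MgSiO3, Florisil, toluene, 80–110 °C) should then move it to C6, the only free position ortho to O5, giving 24. The unsubstituted allyl ethers of ring C cannot form a stabilised allyl cation and should be left alone.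

**Step 3 (ortho-lithiation).** Lithiation may also occur on the other flank of the carbamate, between it and the methoxy group. That would place silicon on the wrong carbon and lead to the 5-methoxy-7-oxygenated series. The fallback sets out from 1 and returns at 7; it secures the position by symmetry, at the price of a statistical mono-triflation late instead of the statistical mono-etherification early. Compound 1 is converted (Et2NCOCl, K2CO3, MeCN) into 5-methoxy-1,3-phenylene bis(N,N-diethylcarbamate) F4, in which the wanted carbon is the only one flanked by two carbamates. Lithiation and silylation (s-BuLi, TMEDA, THF, −78 °C; TMSCl) give 5-methoxy-2-(trimethylsilyl)-1,3-phenylene bis(N,N-diethylcarbamate) F5. LiAlH4 cleaves both carbamates to 5-methoxy-2-(trimethylsilyl)benzene-1,3-diol F6. One equivalent of PhNTf2 with DBU gives 3-hydroxy-5-methoxy-2-(trimethylsilyl)phenyl trifluoromethanesulfonate F7, and MOMCl with iPr2NEt in CH2Cl2 gives 7.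

## Further compounds

F1 | step 9 | 2-hydroxy-4-methoxy-6-(methoxymethoxy)benzaldehyde | COCOc1cc(OC)cc(O)c1C=O
F2 | step 9 | 2-[2,4-bis(allyloxy)phenyl]acetic acid | OC(=O)Cc1ccc(OCC=C)cc1OCC=C
F3 | step 13 | 7-methoxy-5-(3-methylbut-2-enyloxy)-3-[2,4-bis(allyloxy)phenyl]coumarin | COc1cc2oc(=O)c(-c3ccc(OCC=C)cc3OCC=C)cc2c(OCC=C(C)C)c1
F4 | step 3 | 5-methoxy-1,3-phenylene bis(N,N-diethylcarbamate) | CCN(CC)C(=O)Oc1cc(OC)cc(OC(=O)N(CC)CC)c1
F5 | step 3 | 5-methoxy-2-(trimethylsilyl)-1,3-phenylene bis(N,N-diethylcarbamate) | CCN(CC)C(=O)Oc1cc(OC)cc(OC(=O)N(CC)CC)c1[Si](C)(C)C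
F6 | step 3 | 5-methoxy-2-(trimethylsilyl)benzene-1,3-diol | COc1cc(O)c([Si](C)(C)C)c(O)c1
F7 | step 3 | 3-hydroxy-5-methoxy-2-(trimethylsilyl)phenyl trifluoromethanesulfonate | COc1cc(O)c([Si](C)(C)C)c(OS(=O)(=O)C(F)(F)F)c1
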